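Vidalol B is cut at the two bonds joining C4 and C6 of the central ring to the benzylic CH2 carbons. The key step uses two features: each outer ring has its C4' hydroxyl para to C1', the carbon bearing the CH2 bridge, so a benzylic alcohol ionises to a para-quinone methide; and bromine at C2 of the central ring leaves only C4 and C6 unsubstituted, both ortho to two hydroxyls and para to a third. One acid-catalysed operation should therefore attach two molecules of 2,3-dibromo-4-hydroxy-5-methoxybenzyl alcohol to 2-bromophloroglucinol, forming both aryl–CH2 bonds with the benzyl count held at two. The outer catechols are carried as monomethyl ethers and unmasked last.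

Key step: step 4

Remark on the chemistry: the target has no stereocentre, so no configuration has to be set or preserved; commercial phloroglucinol is assumed to be used in its anhydrous form.

Step 1
Reactants: 1 5-bromovanillin (3-bromo-4-hydroxy-5-methoxybenzaldehyde)
Product: 2 2,3-dibromo-4-hydroxy-5-methoxybenzaldehyde (5,6-dibromovanillin)
Conditions: Br2 (1.2 equiv), Fe powder (cat.), AcOH, rt to 50 °C
Reagents that add atoms: bromine, BrBr
Why: Electrophilic aromatic bromination, with FeBr3 formed in the flask activating Br2, should enter at the ring CH para to the methoxy group, since every position ortho or para to the hydroxyl is already occupied and the other CH is only ortho to OMe; this is the established regiochemical outcome for this substrate.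

Step 2
Reactants: 2 2,3-dibromo-4-hydroxy-5-methoxybenzaldehyde
Product: 3 2,3-dibromo-4-hydroxy-5-methoxybenzyl alcohol
Conditions: NaBH4 (1.5 equiv), THF–H2O, 0 °C; then 1 M HCl to pH 6 at 0 °C
Reagents that add atoms: none
Why: NaBH4 carbonyl reduction converts the aldehyde to the primary alcohol while aryl bromides, methyl ether and phenol are inert, and the alcohol-free medium with a near-neutral quench avoids premature ionisation or etherification of the acid-labile 4-hydroxybenzyl alcohol.

Step 3
Reactants: 4 phloroglucinol (benzene-1,3,5-triol)
Product: 5 2-bromobenzene-1,3,5-triol (2-bromophloroglucinol)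
Conditions: NBS (0.95 equiv, portionwise), THF, −78 to 0 °C, dark
Reagents that add atoms: N-bromosuccinimide, O=C1CCC(=O)N1Br
Why: Electrophilic aromatic bromination of a strongly activated arene whose three CH positions are equivalent, so only the degree of bromination needs control; the first bromine lowers ring nucleophilicity, and a slight deficit of NBS at low temperature should stop at the monobromide, which is then freed from residual 4 by chromatography.

Step 4
Reactants: 5 2-bromobenzene-1,3,5-triol (1 equiv); 3 2,3-dibromo-4-hydroxy-5-methoxybenzyl alcohol (2.1 equiv)
Product: 8 2-bromo-4,6-bis(2,3-dibromo-4-hydroxy-5-methoxybenzyl)benzene-1,3,5-triol, via para-quinone methide 6 (not isolated), via mono-benzylated triol 7 (not isolated)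
Conditions: p-TsOH·H2O (10 mol %), 1,4-dioxane, 50 °C, Ar; 3 added slowly
Reagents that add atoms: none
Why: Acid-assisted loss of water from 3, driven by the C4' hydroxyl para to the benzylic carbon, gives para-quinone methide 6, whose exocyclic CH2 is attacked in a 1,6-sense by C4 of triol 5 (ortho to two hydroxyls, para to the third); tautomerisation restores both arenes to give 7, and the same sequence at C6 gives 8. This is a Friedel–Crafts hydroxybenzylation of the kind well established for acid-promoted C-benzylation of phloroglucinols with 4-hydroxybenzyl alcohols. No ring is closed and no stereocentre is formed, so only chemo- and site-selectivity matter. C- over O-alkylation follows because ether formation from a quinone methide is reversible under acid whereas C–C bond formation is sealed by rearomatisation, and the count of two is enforced by the C2 bromine, which leaves no third nucleophilic CH. Self-condensation of 3 should not compete because its only ring CH (C6') sits meta to the hydroxyl on a ring deactivated by two bromines, far less nucleophilic than the trihydroxylated ring. Catalytic sulfonic acid, moderate temperature and slow addition of 3 keep the quinone methide concentration low and should be too mild for ipso-protonation and loss of the C2 bromine.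

Step 5
Reactants: 8 2-bromo-4,6-bis(2,3-dibromo-4-hydroxy-5-methoxybenzyl)benzene-1,3,5-triol
Product: 9 vidalol B (2-bromo-4,6-bis(2,3-dibromo-4,5-dihydroxybenzyl)benzene-1,3,5-triol)
Conditions: BBr3 (10 equiv), CH2Cl2, −78 °C to rt; then ice–H2O
Reagents that add atoms: none
Why: BBr3 ether cleavage (Lewis-acid demethylation) should remove both methyl groups as MeBr and release the two catechols on hydrolysis, while the aryl bromides and the diarylmethane links, on rings that are boron-bound and therefore less electron-rich during the reaction, should persist at low temperature.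

Compound list
1 | 5-bromovanillin (3-bromo-4-hydroxy-5-methoxybenzaldehyde) | COc1cc(C=O)cc(Br)c1O | starting material
2 | 2,3-dibromo-4-hydroxy-5-methoxybenzaldehyde (5,6-dibromovanillin) | COc1cc(C=O)c(Br)c(Br)c1O | intermediate
3 | 2,3-dibromo-4-hydroxy-5-methoxybenzyl alcohol | COc1cc(CO)c(Br)c(Br)c1O | intermediate
4 | phloroglucinol (benzene-1,3,5-triol) | Oc1cc(O)cc(O)c1 | starting material
5 | 2-bromobenzene-1,3,5-triol (2-bromophloroglucinol) | Oc1cc(O)c(Br)c(O)c1 | intermediate
6 | para-quinone methide, 2,3-dibromo-6-methoxy-4-methylidenecyclohexa-2,5-dien-1-one | C=C1C=C(OC)C(=O)C(Br)=C1Br | intermediate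
7 | mono-benzylated triol, 2-bromo-4-(2,3-dibromo-4-hydroxy-5-methoxybenzyl)benzene-1,3,5-triol | COc1cc(Cc2c(O)cc(O)c(Br)c2O)c(Br)c(Br)c1O | intermediate
8 | 2-bromo-4,6-bis(2,3-dibromo-4-hydroxy-5-methoxybenzyl)benzene-1,3,5-triol | Oc1c(Br)c(O)c(Cc2cc(OC)c(O)c(Br)c2Br)c(O)c1Cc1cc(OC)c(O)c(Br)c1Br | intermediate
9 | vidalol B, 2-bromo-4,6-bis(2,3-dibromo-4,5-dihydroxybenzyl)benzene-1,3,5-triol | Oc1cc(Cc2c(O)c(Br)c(O)c(Cc3cc(O)c(O)c(Br)c3Br)c2O)c(Br)c(Br)c1O | target

Total step count: 5.
Longest linear sequence: 4 steps (steps 1, 2, 4 and 5); step 3 supplies the second coupling partner.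

Steps most likely to fail

Step 4. The danger is ipso attack at C2 of the central ring by a proton or by the quinone methide, which would cause loss or migration of the bromine and open a third benzylation site; the second benzylation may also stall. The fallback installs the bromine after the C–C bonds and sets out from phloroglucinol 4 and benzyl alcohol 3. Under the same sulfonic-acid catalysis, quinone methide 6 would be trapped by 4 to give first 2-(2,3-dibromo-4-hydroxy-5-methoxybenzyl)benzene-1,3,5-triol F1 (not isolated) and, with two equivalents of 3, 2,4-bis(2,3-dibromo-4-hydroxy-5-methoxybenzyl)benzene-1,3,5-triol F2. F2 would be separated chromatographically from mono- and tris-benzylated material. NBS (1 equiv, THF, −78 °C, dark) should then brominate the single remaining central CH, which is far more activated than the C6' positions of the outer rings, and the route is rejoined at compound 8.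

Step 3. The danger is over-bromination, since the monobromide is still a very reactive arene, giving a mixture of unreacted triol and mono-, di- and tribromides that is hard to separate. The fallback tempers the ring by O-methylation and sets out from phloroglucinol 4. Me2SO4 and K2CO3 in refluxing acetone should give 1,3,5-trimethoxybenzene F3. NBS (1.0 equiv) in MeCN at 0 °C should then give cleanly 2-bromo-1,3,5-trimethoxybenzene F4. BBr3 in CH2Cl2 (−78 °C to rt, aqueous work-up) would cleave the three methyl ethers and return to compound 5.

Step 5. The danger is acid-induced cleavage of the aryl–CH2 bonds or migration of bromine in the electron-rich polyphenol in the presence of BBr3 and HBr, or incomplete ether cleavage. The fallback removes the methyl group before the coupling and sets out from aldehyde 2. AlCl3 and pyridine in refluxing CH2Cl2 (chelation-assisted demethylation of the guaiacol unit, then dilute HCl) should give 2,3-dibromo-4,5-dihydroxybenzaldehyde F5. NaBH4 in THF–H2O with a pH 6 quench should give 2,3-dibromo-4,5-dihydroxybenzyl alcohol F6. Under the conditions of step 4, two equivalents of F6 would react with triol 5 through 2,3-dibromo-6-hydroxy-4-methylidenecyclohexa-2,5-dien-1-one F7 and 2-bromo-4-(2,3-dibromo-4,5-dihydroxybenzyl)benzene-1,3,5-triol F8 (neither isolated), arriving directly at compound 9 with no step after the coupling.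

Further compounds
F1 | step 4 | 2-(2,3-dibromo-4-hydroxy-5-methoxybenzyl)benzene-1,3,5-triol | COc1cc(Cc2c(O)cc(O)cc2O)c(Br)c(Br)c1O
F2 | step 4 | 2,4-bis(2,3-dibromo-4-hydroxy-5-methoxybenzyl)benzene-1,3,5-triol | Oc1cc(O)c(Cc2cc(OC)c(O)c(Br)c2Br)c(O)c1Cc1cc(OC)c(O)c(Br)c1Br
F3 | step 3 | 1,3,5-trimethoxybenzene | COc1cc(OC)cc(OC)c1
F4 | step 3 | 2-bromo-1,3,5-trimethoxybenzene | COc1cc(OC)c(Br)c(OC)c1
F5 | step 5 | 2,3-dibromo-4,5-dihydroxybenzaldehyde | O=Cc1cc(O)c(O)c(Br)c1Br
F6 | step 5 | 2,3-dibromo-4,5-dihydroxybenzyl alcohol | OCc1cc(O)c(O)c(Br)c1Br
F7 | step 5 | 2,3-dibromo-6-hydroxy-4-methylidenecyclohexa-2,5-dien-1-one | C=C1C=C(O)C(=O)C(Br)=C1Br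
F8 | step 5 | 2-bromo-4-(2,3-dibromo-4,5-dihydroxybenzyl)benzene-1,3,5-triol | Oc1cc(Cc2c(O)cc(O)c(Br)c2O)c(Br)c(Br)c1O
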